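Readings and results stem from a simulated flask with made-up constants, and the scatter is random.

The rate constants of X are unknown, so this flask is reckoned from a ledger of the G charged.

| setting | midnight | spring | flask |
|---|---|---|---|
| G | 0.050 M | 0.050 M | 0.050 M |
| X | 0.37 µM | 0.37 µM | 0.37 µM |
| temperature | 25 °C | 20 °C | 25 °C |
| remark | the very flask that is asked about, followed so far | run made earlier |  |
| time |  |  | 4.0 h |

- midnight (time / min: J / %, G / %): 12.0: 63.8, 36.2; 40.0: 64.4, 36.3; 60.0: 63.6, 36.6; 90.0: 63.0, 35.7; 150: 63.2, 36.8; 180: 63.2, 36.5; 240: 63.7, 35.7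
- spring (time / min: J / %, G / %): 12.0: 91.0, 9.8; 40.0: 91.2, 9.1; 60.0: 91.7, 8.8; 90.0: 91.0, 8.1; 150: 91.4, 9.6; 180: 91.1, 9.0; 240: 92.0, 9.5

(each reading ± 0.5 percentage points)

- removed J is counted in
- what may be going on: X -> D; G + X -> J + X; X -> Q
- additions bring no volume worth counting

- Tuesday's: at 4.0 h take out 90 % of the J then present, then wait 4.0 h
- Friday's: change nothing and wait 4.0 h more
- Thursday's: at 4.0 h raise the temperature by 20 K, then wait 4.0 h
- Wednesday's: at 4.0 h add X, 100 % of the amount charged, then wait 4.0 h

1. J, in percent of the G first charged, at 4.0 h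
2. the remedy with the largest gain of J, or "none" below 2 percentage points (Tuesday's / Friday's / Thursday's / Wednesday's / none)
3. J present, with what was taken out counted in, in percent of the G first charged, after Tuesday's
4. J present, with what was taken out counted in, in percent of the G first charged, after Wednesday's

In the midnight run, the flask asked about, the first entry is J, with a mean of 63.6 % from 12.0 min to 240 min, flat within a scatter of 0.5 percentage points. The second entry is unconverted G, with a mean of 36.3 %. The two sum to 99.9 %, so the books need no third entry. The listed steps run one way, so G standing idle points to stopped X, not to equilibrium. Replacing the curve by its plateau mean gives 85900 moles of J per mole of X charged, the turnover number.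

This reckoning therefore puts J at 63.6 % at 4.0 h. It enters no gain for Tuesday's, Friday's or Thursday's, since none of them supplies working X. Wednesday's dose, at that turnover number, is worth 63.6 % of the G charged, more than the 36.3 % of G remaining. But that mean was earned at higher G than the dose meets, so it marks a ceiling and not an estimate.

The forecast gives 63.5 %, picks Wednesday's, and puts Tuesday's at 63.5 %. For Wednesday's it gives 87 %, a gain of 23 points that stands below that ceiling, reasoning that “a full dose converts the same fraction again”.

The flask gives 63.5 %, Wednesday's as the best remedy, 63.5 % after Tuesday's and 95.5 % after Wednesday's.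

    X → D (k = 2.20 × 10⁻⁴ s⁻¹, Ea = 263 kJ mol⁻¹)
    G + X → J + X, rate k2*[G]^1.5*[X]/(1 + ([G]/Kh2)^1.5) (8.10 mM, k = 2.70 × 10⁶ L¹·⁵ mol⁻¹·⁵ s⁻¹, Ea = 13.0 kJ mol⁻¹)
    X → Q (k = 0.0200 s⁻¹, Ea = 88.0 kJ mol⁻¹)
    (constants at 25 °C)

X passes into Q with a half-life of 0.58 min, far shorter than the 53 min of its passing into D. Half of the turnover of G into J is done by 0.537 min, and 0 % of the catalyst is live at 240 min. Wednesday's dose, starting from 37 % of G, earned 43300 turnovers, half of 85900.

In the neighbour flask with 1.5 × 10⁻⁷ M of X, 85900 turnovers give 25.8 % of J. The computed result there is 27.0 %, with 73.0 % of G remaining.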